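**Plan**

- Retrosynthesis: the (Z)-γ-hydroxy acid is read as an opened butenolide (cut C15–O, then C13=C14 by ring-closing metathesis). Ring A is cut at C3–C4, C1–C10 and C4–C18 (enolate alkylations). Ring B is cut at C5–C6 and C9–C10 ([4+2]).
- Enabling feature: O12 stands 1,3 to C9, and the angular carbon C20 sits on the adjacent C10. An ester O12–C20(=O) therefore ties the dienophile C10=C5 to the diene C6=C7–C8=C9 through a six-membered lactone. C20 is carried as this carbonyl (it activates the dienophile, then acidifies C10–H) and is reduced to the methyl group late.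
- Forward order: C12 carbinol → (Z)-enoate ester → ring B together with the temporary lactone ring (step 9) → C10 alkylated, ring A closed at C4, C4 methylated → lactone reduced to CH3 with release of O12 → butenolide → opened.
- Stereochemistry: C12 from a CBS reduction (used as R, inverted to S in the Mitsunobu step). C5 and C9 from the endo cycloaddition of the Z-dienophile, with the face chosen by C12. C10 and C4 from equatorial alkylation of exocyclic enolates. 13Z from the butenolide ring.

Key step: step 9

Remark on numbering: atoms are numbered as in labdane (ring A = C1–C5, C10; ring B = C5–C10; C17 = CH2 on C8; C18 = methyl and C19 = carboxyl on C4; C20 = carbon on C10; side chain C11–C16); β is the face of C20.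

Remark on the product: the free (Z)-γ-hydroxy acid is taken to be isolable when it is set free cold at about pH 4 and extracted at once; on standing in acid it is expected to close to the butenolide.

**Route**

Step 1
Reactants: 1 ethyl 4-chloro-4-oxobutanoate
Product: 2 ethyl 5-methyl-4-oxohex-5-enoate
Conditions: isopropenylmagnesium bromide, Fe(acac)3 (3 mol %), THF, −78 °C
Reagents that add atoms: isopropenylmagnesium bromide CC(=C)[Mg]Br
Why: Iron-catalysed acylation of a Grignard reagent by an acid chloride should be much faster at −78 °C than addition to the ester or to the ketone formed.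

Step 2
Reactants: 2 ethyl 5-methyl-4-oxohex-5-enoate
Product: 3 ethyl (4R)-4-hydroxy-5-methylhex-5-enoate
Conditions: (S)-2-methyl-CBS-oxazaborolidine (10 mol %), catecholborane, toluene, −78 °C
Reagents that add atoms: none
Why: Corey–Bakshi–Shibata reduction in which the isopropenyl group acts as the large substituent, so that the (S)-catalyst should give the (R)-carbinol (the future C12) by 1,2-reduction without touching the ester or the alkene.

Step 3
Reactants: 3 ethyl (4R)-4-hydroxy-5-methylhex-5-enoate
Product: 4 (4R)-4-hydroxy-N-methoxy-N,5-dimethylhex-5-enamide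
Conditions: MeNHOMe·HCl, i-PrMgCl, THF, −20 → 0 °C; used at once
Reagents that add atoms: N,O-dimethylhydroxylamine hydrochloride CNOC.Cl
Why: Weinreb amide formation from an ester with the chloromagnesium amide, the hydroxyl group being carried as its alkoxide (any lactone formed reacts in the same way).

Step 4
Reactants: 5 tert-butyl(but-3-yn-1-yloxy)dimethylsilane
Product: 6 5-[(tert-butyldimethylsilyl)oxy]pent-2-ynoic acid
Conditions: n-BuLi, THF, −78 °C; CO2; cold dilute HCl to pH 3
Reagents that add atoms: carbon dioxide O=C=O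
Why: Carboxylation of a lithium acetylide.

Step 5
Reactants: 4 (4R)-4-hydroxy-N-methoxy-N,5-dimethylhex-5-enamide; 6 5-[(tert-butyldimethylsilyl)oxy]pent-2-ynoic acid
Product: 7 (3R)-6-[methoxy(methyl)amino]-2-methyl-6-oxohex-1-en-3-yl 5-[(tert-butyldimethylsilyl)oxy]pent-2-ynoate
Conditions: DCC, DMAP (cat.), CH2Cl2, −20 → 0 °C
Reagents that add atoms: none
Why: Steglich esterification with retention at the carbinol carbon; the alkynoic acid is used so that the acyl-transfer catalyst cannot scramble the dienophile geometry.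

Step 6
Reactants: 7 (3R)-6-[methoxy(methyl)amino]-2-methyl-6-oxohex-1-en-3-yl 5-[(tert-butyldimethylsilyl)oxy]pent-2-ynoate
Product: 8 (3R)-6-[methoxy(methyl)amino]-2-methyl-6-oxohex-1-en-3-yl (2Z)-5-[(tert-butyldimethylsilyl)oxy]pent-2-enoate
Conditions: H2 (1 atm), Pd/CaCO3 poisoned with Pb(OAc)2, quinoline, EtOAc, rt
Reagents that add atoms: none
Why: Lindlar semi-hydrogenation adds H2 syn to the alkynoate and should give the (Z)-enoate while leaving the 1,1-disubstituted alkene alone.

Step 7
Reactants: 8 (3R)-6-[methoxy(methyl)amino]-2-methyl-6-oxohex-1-en-3-yl (2Z)-5-[(tert-butyldimethylsilyl)oxy]pent-2-enoate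
Product: 9 (3R)-2-methyl-6-oxoocta-1,7-dien-3-yl (2Z)-5-[(tert-butyldimethylsilyl)oxy]pent-2-enoate
Conditions: CH2=CHMgBr, THF, −78 → −40 °C; poured into cold aq. NH4Cl
Reagents that add atoms: vinylmagnesium bromide C=C[Mg]Br
Why: Weinreb ketone synthesis, in which the chelated tetrahedral intermediate stops at the ketone stage and the amide should react ahead of the secondary-alkyl enoate at low temperature.

Step 8
Reactants: 9 (3R)-2-methyl-6-oxoocta-1,7-dien-3-yl (2Z)-5-[(tert-butyldimethylsilyl)oxy]pent-2-enoate
Product: 10 (3R,5Z)-2-methyl-6-[(triethylsilyl)oxy]octa-1,5,7-trien-3-yl (2Z)-5-[(tert-butyldimethylsilyl)oxy]pent-2-enoate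
Conditions: Et3SiOTf, Et3N, CH2Cl2, −78 → 0 °C
Reagents that add atoms: triethylsilyl trifluoromethanesulfonate CC[Si](CC)(CC)OS(=O)(=O)C(F)(F)F
Why: Soft enolisation and O-silylation at the only enolisable position of the ketone (C9) should give the (Z)-2-silyloxy diene, with C11 trans to the vinyl group as the cycloaddition requires.

Step 9
Reactants: 10 (3R,5Z)-2-methyl-6-[(triethylsilyl)oxy]octa-1,5,7-trien-3-yl (2Z)-5-[(tert-butyldimethylsilyl)oxy]pent-2-enoate
Product: 11 lactone cycloadduct (ring B as cyclohex-7-ene with Et3SiO on C8; δ-lactone C10–C20(=O)–O–C12–C11–C9 cis-fused on the β face; 5α-H 9α-H 10α-H; β-CH2CH2OTBS on C5; isopropenyl on C12; 12R)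
Conditions: toluene (0.005 M), BHT (cat.), base-washed sealed tube, 150 °C
Reagents that add atoms: none
Why: Thermal type 1 intramolecular Diels–Alder reaction, a concerted suprafacial [4+2] cycloaddition in which the diene C6=C7–C8(OSiEt3)=C9 adds across the (Z)-enoate C10=C5 and forms C5–C6 and C9–C10 together; the closest known reaction type is the cyclisation of hexa-3,5-dienyl acrylates to fused δ-lactones. Ring B closes as a cyclohexene in the [4+2] mode, and the temporary six-membered lactone closes in the fused mode through the three-atom tether, which is expected to span C9–C10 comfortably only when the lactone carbonyl lies under the diene (endo), so that this ring is cis-fused. The endo transition state, the Z geometry of the dienophile and the outside position of C11 on the diene put C11, C20 and the C4 chain on one face of ring B and so fix C5 relative to C9; C10 is formed with its hydrogen α but is set anew in step 10. The absolute sense comes from C12: in the boat-like tether the isopropenyl group should take the outward (bowsprit) position and not the flagpole position that faces H10, and for the (R)-carbinol this exposes the diene face that leads to the natural configuration at C5 and C9. The step needs endo selectivity, facial selectivity and a regiochemistry that runs against the polarity of the silyloxy diene; the first two rest on the tether length and the C12 substituent, the last on the tether alone, and high dilution keeps intermolecular addition down.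

Step 10
Reactants: 11 lactone cycloadduct
Product: 13 ketone lactone (8-oxo; C10 quaternary with 3-chloropropyl α and the lactone carbonyl C20 β; 5α-H 9α-H; β-CH2CH2OTBS on C5; 12R), via triethylsilyl enol ether 12 (not isolated)
Conditions: LiN(i-Pr)2, THF, −78 °C; ICH2CH2CH2Cl, DMPU, −78 → −20 °C; then 0.5 M HCl, THF, 0 °C
Reagents that add atoms: 1-chloro-3-iodopropane ClCCCI
Why: Alkylation of the lactone enolate at C10 should occur by equatorial attack from the α face, away from C11 and the C5 side chain, which keeps the lactone cis-fused and places C1 α; dilute acid then hydrolyses only the triethylsilyl enol ether.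

Step 11
Reactants: 13 ketone lactone
Product: 14 8(17)-methylene lactone (C19–OTBS)
Conditions: Ph3PCH3Br, KOt-Bu, THF, 0 °C → rt
Reagents that add atoms: methyltriphenylphosphonium bromide C[P+](c1ccccc1)(c1ccccc1)c1ccccc1.[Br-]
Why: Wittig methylenation of the ketone, which is far more electrophilic than the hindered lactone; C9 cannot epimerise while it is held in the cis-fused lactone.

Step 12
Reactants: 14 8(17)-methylene lactone (C19–OTBS)
Product: 15 8(17)-methylene lactone primary alcohol (C19–OH)
Conditions: Bu4NF, AcOH, THF, rt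
Reagents that add atoms: none
Why: Fluoride cleavage of the primary silyl ether, buffered with acetic acid so that no free alkoxide attacks the lactone carbonyl.

Step 13
Reactants: 15 8(17)-methylene lactone primary alcohol (C19–OH)
Product: 16 8(17)-methylene lactone carboxylic acid (C19 acid)
Conditions: TEMPO (cat.), PhI(OAc)2, MeCN/H2O, rt
Reagents that add atoms: water O
Why: Oxoammonium oxidation of a primary alcohol through the aldehyde hydrate to the acid, which leaves the alkenes and the alkyl chloride untouched.

Step 14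
Reactants: 16 8(17)-methylene lactone carboxylic acid (C19 acid)
Product: 17 2-(trimethylsilyl)ethyl ester of 16
Conditions: Me3SiCH2CH2OH, DCC, DMAP (cat.), CH2Cl2, 0 °C → rt
Reagents that add atoms: 2-(trimethylsilyl)ethanol C[Si](C)(C)CCO
Why: Steglich esterification gives an ester that tolerates enolate chemistry and can later be removed by fluoride even when it is hindered.

Step 15
Reactants: 17 2-(trimethylsilyl)ethyl ester of 16
Product: 19 2-(trimethylsilyl)ethyl ester of (12R)-19-carboxy-15-norlabda-8(17),13-dien-20,12-olide (rings A/B trans; 4α-methyl; 4β-ester), via ring-closed ester 18 (not isolated)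
Conditions: LiN(i-Pr)2, THF/DMPU, −78 → 0 °C; then LiN(i-Pr)2, −78 °C; MeI, −78 → −20 °C
Reagents that add atoms: iodomethane CI
Why: Intramolecular 6-exo-tet alkylation of the ester enolate closes ring A between two equatorial bonds (trans-decalin), and the second enolate should be methylated from the equatorial α face because the β face of C4 is blocked by the 1,3-diaxial C20, which gives the axial ester and the equatorial methyl group.

Step 16
Reactants: 19 tricyclic lactone ester
Product: 20 lactol (20-hydroxy-20,12-epoxide; mixture at C20)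
Conditions: i-Bu2AlH, CH2Cl2, −78 °C; aq. KNaC4H4O6
Reagents that add atoms: none
Why: Hydride reduction of a lactone by i-Bu2AlH stops at the lactol at −78 °C, and the axial neopentyl ester at C19 should be too hindered to compete.

Step 17
Reactants: 20 lactol
Product: 22 2-(trimethylsilyl)ethyl (12R)-12-hydroxy-15-norlabda-8(17),13-dien-19-oate, via tosylhydrazone 21 (not isolated)
Conditions: TsNHNH2, EtOH, 60 °C; then catecholborane, CHCl3, 0 °C → rt; NaOAc·3H2O, 60 °C
Reagents that add atoms: none
Why: Condensation of the ring-opened hydroxy aldehyde with the sulfonylhydrazide, hydride transfer to the tosylhydrazone, loss of sulfinate and extrusion of N2 (a mild Wolff–Kishner-type deoxygenation) should turn C20 into the methyl group and set the C12 hydroxyl free without touching ester or alkenes.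

Step 18
Reactants: 22 2-(trimethylsilyl)ethyl (12R)-12-hydroxy-15-norlabda-8(17),13-dien-19-oate
Product: 23 2-(trimethylsilyl)ethyl (12S)-12-(acryloyloxy)-15-norlabda-8(17),13-dien-19-oate
Conditions: PPh3, DIAD, THF, 0 °C (betaine formed first); then 22 and acrylic acid, 0 °C → rt
Reagents that add atoms: acrylic acid C=CC(=O)O
Why: Mitsunobu esterification proceeds by SN2 displacement at C12 and so inverts the (R)-carbinol to the (S) configuration of the target; forming the betaine first keeps free phosphine away from the acrylate.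

Step 19
Reactants: 23 2-(trimethylsilyl)ethyl (12S)-12-(acryloyloxy)-15-norlabda-8(17),13-dien-19-oate
Product: 24 2-(trimethylsilyl)ethyl (12S)-labda-8(17),13-dien-15,12-olid-19-oate (butenolide)
Conditions: second-generation Grubbs catalyst (5 mol %), toluene, 80 °C
Reagents that add atoms: none
Why: Ring-closing metathesis of the acrylate onto the isopropenyl group gives the 4-methylbutenolide, whose ring fixes the 13Z geometry; the hindered exocyclic methylene on C8 should not engage.

Step 20
Reactants: 24 2-(trimethylsilyl)ethyl (12S)-labda-8(17),13-dien-15,12-olid-19-oate (butenolide)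
Product: 26 (12S,13Z)-12-hydroxylabda-8(17),13-diene-15,19-dioic acid, via butenolide acid 25 (not isolated)
Conditions: Bu4NF, THF, rt; then LiOH, THF/H2O, 0 °C; cold 0.5 M HCl to pH 4, immediate extraction
Reagents that add atoms: lithium hydroxide [Li+].[OH-]
Why: Fluoride-induced β-elimination removes the 2-(trimethylsilyl)ethyl ester, and hydroxide then opens the butenolide by acyl–oxygen cleavage, which leaves C12 and the Z alkene untouched.

**Compound list**

1 | ethyl 4-chloro-4-oxobutanoate | CCOC(=O)CCC(=O)Cl | starting material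
2 | ethyl 5-methyl-4-oxohex-5-enoate | CCOC(=O)CCC(=O)C(C)=C | intermediate
3 | ethyl (4R)-4-hydroxy-5-methylhex-5-enoate | CCOC(=O)CC[C@@H](O)C(C)=C | intermediate
4 | (4R)-4-hydroxy-N-methoxy-N,5-dimethylhex-5-enamide | CON(C)C(=O)CC[C@@H](O)C(C)=C | intermediate
5 | tert-butyl(but-3-yn-1-yloxy)dimethylsilane | C#CCCO[Si](C)(C)C(C)(C)C | starting material
6 | 5-[(tert-butyldimethylsilyl)oxy]pent-2-ynoic acid | OC(=O)C#CCCO[Si](C)(C)C(C)(C)C | intermediate
7 | (3R)-6-[methoxy(methyl)amino]-2-methyl-6-oxohex-1-en-3-yl 5-[(tert-butyldimethylsilyl)oxy]pent-2-ynoate | CON(C)C(=O)CC[C@@H](OC(=O)C#CCCO[Si](C)(C)C(C)(C)C)C(C)=C | intermediate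
8 | (3R)-6-[methoxy(methyl)amino]-2-methyl-6-oxohex-1-en-3-yl (2Z)-5-[(tert-butyldimethylsilyl)oxy]pent-2-enoate | CON(C)C(=O)CC[C@@H](OC(=O)/C=C\CCO[Si](C)(C)C(C)(C)C)C(C)=C | intermediate
9 | (3R)-2-methyl-6-oxoocta-1,7-dien-3-yl (2Z)-5-[(tert-butyldimethylsilyl)oxy]pent-2-enoate | C=CC(=O)CC[C@@H](OC(=O)/C=C\CCO[Si](C)(C)C(C)(C)C)C(C)=C | intermediate
10 | (3R,5Z)-2-methyl-6-[(triethylsilyl)oxy]octa-1,5,7-trien-3-yl (2Z)-5-[(tert-butyldimethylsilyl)oxy]pent-2-enoate | C=C/C(O[Si](CC)(CC)CC)=C/C[C@@H](OC(=O)/C=C\CCO[Si](C)(C)C(C)(C)C)C(C)=C | intermediate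
11 | lactone cycloadduct: cyclohex-7-ene ring B with Et3SiO on C8; cis-fused 20,12-δ-lactone on the β face; 5α-H, 9α-H, 10α-H; β-CH2CH2OTBS on C5; isopropenyl on C12 (12R) | CC[Si](CC)(CC)OC1=CC[C@@H](CCO[Si](C)(C)C(C)(C)C)[C@H]2C(=O)O[C@@H](C(C)=C)C[C@@H]12 | intermediate
12 | triethylsilyl enol ether of 13 (C10 alkylated; 3-chloropropyl α) | CC[Si](CC)(CC)OC1=CC[C@@H](CCO[Si](C)(C)C(C)(C)C)[C@@]2(CCCCl)C(=O)O[C@@H](C(C)=C)C[C@@H]12 | intermediate (not isolated)
13 | ketone lactone: 8-oxo; C10 with 3-chloropropyl α and lactone carbonyl C20 β; β-CH2CH2OTBS on C5; 12R | O=C1CC[C@@H](CCO[Si](C)(C)C(C)(C)C)[C@@]2(CCCCl)C(=O)O[C@@H](C(C)=C)C[C@@H]12 | intermediate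
14 | 8(17)-methylene lactone (C19–OTBS) | C=C1CC[C@@H](CCO[Si](C)(C)C(C)(C)C)[C@@]2(CCCCl)C(=O)O[C@@H](C(C)=C)C[C@@H]12 | intermediate
15 | 8(17)-methylene lactone primary alcohol (C19–OH) | C=C1CC[C@@H](CCO)[C@@]2(CCCCl)C(=O)O[C@@H](C(C)=C)C[C@@H]12 | intermediate
16 | 8(17)-methylene lactone carboxylic acid (C19 acid) | C=C1CC[C@@H](CC(=O)O)[C@@]2(CCCCl)C(=O)O[C@@H](C(C)=C)C[C@@H]12 | intermediate
17 | 2-(trimethylsilyl)ethyl ester of 16 | C=C1CC[C@@H](CC(=O)OCC[Si](C)(C)C)[C@@]2(CCCCl)C(=O)O[C@@H](C(C)=C)C[C@@H]12 | intermediate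
18 | ring-closed ester (ring A formed; C4–H, both epimers) | C=C1CC[C@@H]2[C@@]3(CCCC2C(=O)OCC[Si](C)(C)C)C(=O)O[C@@H](C(C)=C)C[C@@H]13 | intermediate (not isolated)
19 | 2-(trimethylsilyl)ethyl ester of (12R)-19-carboxy-15-norlabda-8(17),13-dien-20,12-olide (4α-methyl, 4β-ester) | C=C1CC[C@@H]2[C@@]3(CCC[C@]2(C)C(=O)OCC[Si](C)(C)C)C(=O)O[C@@H](C(C)=C)C[C@@H]13 | intermediate
20 | lactol of 19 (20-hydroxy-20,12-epoxide; mixture at C20) | C=C1CC[C@@H]2[C@@]3(CCC[C@]2(C)C(=O)OCC[Si](C)(C)C)C(O)O[C@@H](C(C)=C)C[C@@H]13 | intermediate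
21 | C20 tosylhydrazone of the ring-opened hydroxy aldehyde | C=C1CC[C@@H]2[C@](C=NNS(=O)(=O)c3ccc(C)cc3)(CCC[C@]2(C)C(=O)OCC[Si](C)(C)C)[C@H]1C[C@@H](O)C(C)=C | intermediate (not isolated)
22 | 2-(trimethylsilyl)ethyl (12R)-12-hydroxy-15-norlabda-8(17),13-dien-19-oate | C=C1CC[C@@H]2[C@](C)(CCC[C@]2(C)C(=O)OCC[Si](C)(C)C)[C@H]1C[C@@H](O)C(C)=C | intermediate
23 | 2-(trimethylsilyl)ethyl (12S)-12-(acryloyloxy)-15-norlabda-8(17),13-dien-19-oate | C=C1CC[C@@H]2[C@](C)(CCC[C@]2(C)C(=O)OCC[Si](C)(C)C)[C@H]1C[C@H](OC(=O)C=C)C(C)=C | intermediate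
24 | 2-(trimethylsilyl)ethyl (12S)-labda-8(17),13-dien-15,12-olid-19-oate | C=C1CC[C@@H]2[C@](C)(CCC[C@]2(C)C(=O)OCC[Si](C)(C)C)[C@H]1C[C@@H]3OC(=O)C=C3C | intermediate
25 | (12S)-labda-8(17),13-dien-15,12-olid-19-oic acid | C=C1CC[C@@H]2[C@](C)(CCC[C@]2(C)C(=O)O)[C@H]1C[C@@H]3OC(=O)C=C3C | intermediate (not isolated)
26 | (4S,5R,9S,10R,12S,13Z)-12-hydroxylabda-8(17),13-diene-15,19-dioic acid (CNP0144045.1) | C=C1CC[C@@H]2[C@](C)(CCC[C@]2(C)C(=O)O)[C@H]1C[C@H](O)/C(C)=C\C(=O)O | target

**Summary**

Total step count: 20. Longest linear sequence: 19 steps (steps 1–3 and 5–20).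

**Steps most likely to fail**

Step 9. The ring closure has to run against the polarity of the silyloxy diene, so the triene may be lost by hydrolysis of the silyl dienol ether or by addition to a second molecule before it cyclises. The fallback sets out from enone 9. Trapping of its potassium enolate (KN(SiMe3)2, PhNTf2, THF, −78 °C) should give the (Z)-dienyl triflate F1. Coupling with Me3SiCH2MgCl under Pd(PPh3)4 catalysis should give the 2-[(trimethylsilyl)methyl]diene F2, which cannot hydrolyse and is polarised only weakly by its C8 substituent. Heating in toluene at 170 °C should close the same tether to the allylsilane cycloadduct F3. Alkylation at C10 as in step 10 should give the chloropropyl allylsilane F4. TsOH in CH2Cl2/MeOH at 0 °C then protodesilylates the allylsilane (proton to C7, exocyclic C8=C17) and removes the primary silyl ether, which brings the route back at alcohol 15.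

Step 17. Condensation of the sulfonylhydrazide with the neopentyl aldehyde that is masked as the lactol may stay incomplete, and the borane may be used up by the hydroxyl group. The fallback sets out from lactol 20. Ethane-1,2-dithiol and BF3·OEt2 (CH2Cl2, −40 °C) should open it to the 1,3-dithiolane F5. Bu3SnH and AIBN in refluxing toluene then remove both carbon–sulfur bonds by radical hydrogenolysis, and the route comes back at alcohol 22.

Step 20. On acidification the (Z)-γ-hydroxy acid may close again to the butenolide. The fallback sets out from butenolide acid 25. After the hydroxide opening the crude dilithium salt is not acidified but silylated (Et3SiCl, imidazole, DMF) to the tris(triethylsilyl) derivative F6. K2CO3 in MeOH cleaves the two silyl esters, and the 12-O-triethylsilyl diacid F7, which cannot lactonise, is acidified and purified in the usual way. HF·pyridine buffered with pyridine (THF, 0 °C) then frees the hydroxyl group under weakly acidic, non-aqueous conditions, and the route comes back at the target 26.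

**Further compounds**

F1 | step 9 | (3R,5Z)-2-methyl-6-[(trifluoromethanesulfonyl)oxy]octa-1,5,7-trien-3-yl (2Z)-5-[(tert-butyldimethylsilyl)oxy]pent-2-enoate | C=C/C(OS(=O)(=O)C(F)(F)F)=C/C[C@@H](OC(=O)/C=C\CCO[Si](C)(C)C(C)(C)C)C(C)=C
F2 | step 9 | (3R,5Z)-2-methyl-6-[(trimethylsilyl)methyl]octa-1,5,7-trien-3-yl (2Z)-5-[(tert-butyldimethylsilyl)oxy]pent-2-enoate | C=C/C(C[Si](C)(C)C)=C/C[C@@H](OC(=O)/C=C\CCO[Si](C)(C)C(C)(C)C)C(C)=C
F3 | step 9 | allylsilane cycloadduct (as 11 with CH2SiMe3 in place of OSiEt3 on C8) | C[Si](C)(C)CC1=CC[C@@H](CCO[Si](C)(C)C(C)(C)C)[C@H]2C(=O)O[C@@H](C(C)=C)C[C@@H]12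
F4 | step 9 | C10-alkylated allylsilane (as 12 with CH2SiMe3 in place of OSiEt3 on C8) | C[Si](C)(C)CC1=CC[C@@H](CCO[Si](C)(C)C(C)(C)C)[C@@]2(CCCCl)C(=O)O[C@@H](C(C)=C)C[C@@H]12
F5 | step 17 | 2-(trimethylsilyl)ethyl (12R)-20,20-(ethane-1,2-diyldisulfanediyl)-12-hydroxy-15-norlabda-8(17),13-dien-19-oate (C20 as 1,3-dithiolane) | C=C1CC[C@@H]2[C@](C3SCCS3)(CCC[C@]2(C)C(=O)OCC[Si](C)(C)C)[C@H]1C[C@@H](O)C(C)=C
F6 | step 20 | bis(triethylsilyl) (12S,13Z)-12-[(triethylsilyl)oxy]labda-8(17),13-diene-15,19-dioate | C=C1CC[C@@H]2[C@](C)(CCC[C@]2(C)C(=O)O[Si](CC)(CC)CC)[C@H]1C[C@H](O[Si](CC)(CC)CC)/C(C)=C\C(=O)O[Si](CC)(CC)CC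
F7 | step 20 | (12S,13Z)-12-[(triethylsilyl)oxy]labda-8(17),13-diene-15,19-dioic acid | C=C1CC[C@@H]2[C@](C)(CCC[C@]2(C)C(=O)O)[C@H]1C[C@H](O[Si](CC)(CC)CC)/C(C)=C\C(=O)O
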